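**Retrosynthetic overview**

1. Target ⇐ tricetin: diphenylmethylene ketal on two adjacent ring B hydroxyls, sulfation of O7 and of the remaining ring B hydroxyl (O5 stays hydrogen-bonded to the C4 carbonyl), ketal hydrogenolysis; tricetin ⇐ its 5,3',4',5'-tetramethyl ether (BBr3).
2. Feature used: ring A carries oxygens at C5 and C7 in a 1,3-relation, matching C1 and C3 of a 1,1-dimethoxy-3-silyloxybutadiene, and its C4a=C8a bond is the enone double bond of ring C next to the C4 carbonyl.
3. Key disconnection: ring A of 7-hydroxy-5,3',4',5'-tetramethoxyflavone is cut at C8–C8a and C4a–C5 ⇒ 5-nitro-2-(3,4,5-trimethoxyphenyl)-4-pyranone + 1,1-dimethoxy-3-(trimethylsilyloxy)butadiene ([4+2], then loss of HNO2 and MeOH).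
4. Nitropyranone ⇐ α-nitro ynone (one carbon from orthoformate, 6-endo-dig oxa-Michael closes ring C) ⇐ aryl ynal + nitromethane ⇐ aryl alkyne; diene ⇐ 1,1-dimethoxyethene + acetyl chloride.
5. Ring order: ring B is bought, ring C is closed in step 4, ring A in step 7.

Key step: step 7

Remark: the target is drawn as the free bis(hydrogen sulfate); because aryl hydrogen sulfates are best handled as salts, the sulfates are carried as triethylammonium salts and the free acid is released only in the last operation (cold H+ exchange resin, freeze-drying).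

**Route**

Step 1
Reactants: 1 5-ethynyl-1,2,3-trimethoxybenzene
Product: 2 3-(3,4,5-trimethoxyphenyl)prop-2-ynal
Conditions: n-BuLi, THF, −78 °C; DMF, −78 → 0 °C; inverse quench into cold 1 M aq HCl
Reagents that add atoms: N,N-dimethylformamide, CN(C)C=O
Why: Formylation of a lithium acetylide with DMF; the lithium hemiaminal alkoxide survives until the acidic inverse quench, which frees the ynal while dimethylamine is protonated and cannot add to it.

Step 2
Reactants: 2 3-(3,4,5-trimethoxyphenyl)prop-2-ynal; 3 nitromethane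
Product: 4 1-nitro-4-(3,4,5-trimethoxyphenyl)but-3-yn-2-ol (racemic)
Conditions: MeNO2 (5 equiv), i-Pr2NEt (10 mol %), THF, 0 °C
Reagents that add atoms: none
Why: Henry (nitroaldol) reaction, in which 1,2-addition of the nitronate to the aldehyde should outrun conjugate addition to the ynal; the new carbinol stereocentre forms racemic and is removed by the oxidation in step 3.

Step 3
Reactants: 4 1-nitro-4-(3,4,5-trimethoxyphenyl)but-3-yn-2-ol
Product: 5 1-nitro-4-(3,4,5-trimethoxyphenyl)but-3-yn-2-one
Conditions: Dess–Martin periodinane, CH2Cl2, 0 → 25 °C; aq Na2S2O3 (pH 5)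
Reagents that add atoms: none
Why: Dess–Martin oxidation of a secondary propargylic β-nitro alcohol to the α-nitro ketone; the non-basic medium avoids retro-Henry cleavage and dehydration to the nitroenyne.

Step 4
Reactants: 5 1-nitro-4-(3,4,5-trimethoxyphenyl)but-3-yn-2-one
Product: 8 5-nitro-2-(3,4,5-trimethoxyphenyl)-4H-pyran-4-one, via ethoxymethylene nitro ynone 6 (not isolated), via hydroxymethylene nitro ynone 7 (not isolated)
Conditions: HC(OEt)3, Ac2O, 100 °C; evaporate; TsOH·H2O (10 mol %), MeCN/H2O 20:1, 60 °C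
Reagents that add atoms: triethyl orthoformate, CCOC(OCC)OCC; water, O
Why: Orthoester condensation at the CH2 flanked by nitro and carbonyl (as in the ethoxymethylenation of nitroacetic esters), hydrolysis of the enol ether, and acid-catalysed 6-endo-dig oxa-Michael addition of the enol oxygen to the ynone β-carbon should close ring C as the γ-pyranone, the 5-exo mode being an anti-Michael addition.

Step 5
Reactants: 9 1,1-dimethoxyethene (2 equiv); 10 acetyl chloride
Product: 11 4,4-dimethoxybut-3-en-2-one
Conditions: Et2O, 0 → 25 °C; distil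
Reagents that add atoms: none
Why: C-acylation of a ketene acetal by an acid chloride; the second equivalent of the ketene acetal takes up the HCl (as methyl acetate and chloromethane), so the acid-labile β,β-dimethoxy enone should survive.

Step 6
Reactants: 11 4,4-dimethoxybut-3-en-2-one
Product: 12 1,1-dimethoxy-3-(trimethylsilyloxy)buta-1,3-diene
Conditions: LiN(i-Pr)2, THF, −78 °C; Me3SiCl, −78 → 25 °C; distil
Reagents that add atoms: chlorotrimethylsilane, C[Si](C)(C)Cl
Why: Kinetic deprotonation at the methyl group (the only enolisable sp3 position) and O-silylation of the cross-conjugated enolate give the 2-silyloxy diene, the standard entry to Danishefsky- and Brassard-type dienes.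

Step 7
Reactants: 8 5-nitro-2-(3,4,5-trimethoxyphenyl)-4H-pyran-4-one; 12 1,1-dimethoxy-3-(trimethylsilyloxy)buta-1,3-diene
Product: 16 7-hydroxy-5-methoxy-2-(3,4,5-trimethoxyphenyl)-4H-chromen-4-one (7-hydroxy-5,3',4',5'-tetramethoxyflavone), via cis cycloadduct 13 (not isolated), via dihydrochromenone ketal 14 (not isolated), via 7-O-trimethylsilyl flavone 15 (not isolated)
Conditions: 12 (2.5 equiv), NaHCO3 (powder), PhMe, 25 → 80 °C; then K2CO3 (cat.), MeOH, 25 °C; AcOH
Reagents that add atoms: none
Why: Proposed new method: the C5=C6 bond of 8, made strongly electron-poor by the nitro group on C5 and the C4 carbonyl, should take up the electron-rich diene 12 in a polar, asynchronous Diels–Alder reaction in which the CH2 terminus of 12 bonds first to C6 (future C8–C8a) and the ketene acetal carbon then closes onto the nitro-bearing C5 (future C4a–C5); the closest known reactions are the cycloadditions of 3-nitrochromones and of haloquinones with oxygenated silyloxy dienes, which end with loss of nitrous acid or hydrogen halide to give hydroxyxanthones and anthraquinones, whereas a monocyclic 3-nitro-4-pyranone has not been used in this way. Ring A is closed by an intermolecular [4+2] cycloaddition that fuses a six-membered carbocycle onto ring C. The two stereocentres of adduct 13 (C4a and C8a) should come out cis because the diene adds suprafacially to the ring alkene; they are racemic and both vanish on aromatisation. The cis relation of NO2 and H allows syn elimination of nitrous acid (taken up by NaHCO3) to 14, 1,4-elimination of methanol from the ketal then gives aryl silyl ether 15, and methanolysis frees the 7-phenol. Site selectivity for C5=C6 over the aryl-substituted C2=C3 bond is secured by the nitro group, which activates only the bond that carries it. Regioselectivity is secured by C6 being β to both the carbonyl and the nitro group, so the nucleophilic CH2 terminus goes there and the diene oxygens end up at C5 (OMe) and C7 (OH).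

Step 8
Reactants: 16 7-hydroxy-5,3',4',5'-tetramethoxyflavone
Product: 17 tricetin, 5,7-dihydroxy-2-(3,4,5-trihydroxyphenyl)-4H-chromen-4-one
Conditions: BBr3 (8 equiv), CH2Cl2, −78 → 25 °C; MeOH, then H2O
Reagents that add atoms: none
Why: BBr3 cleavage of aryl methyl ethers; all four ethers should be cleaved, the peri 5-OMe fastest through chelation to the C4 carbonyl, and the flavone core is inert to the Lewis acid.

Step 9
Reactants: 17 tricetin
Product: 18 5,7-dihydroxy-2-(7-hydroxy-2,2-diphenyl-1,3-benzodioxol-5-yl)-4H-chromen-4-one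
Conditions: Ph2CCl2 (1.3 equiv), Ph2O, 175 °C
Reagents that add atoms: dichlorodiphenylmethane, ClC(Cl)(c1ccccc1)c1ccccc1
Why: Diphenylmethylene ketal formation needs two ortho hydroxyls, which only ring B offers; its triol is symmetric, so either adjacent pair gives the same 1,3-benzodioxole and leaves one ring B hydroxyl free.

Step 10
Reactants: 18 5,7-dihydroxy-2-(7-hydroxy-2,2-diphenyl-1,3-benzodioxol-5-yl)-4H-chromen-4-one
Product: 19 bis(triethylammonium) salt of the 7-sulfate and ring B 7-sulfate of 18 (5-hydroxyl free)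
Conditions: SO3·NEt3 (6 equiv), DMF, 50 °C; Sephadex LH-20 (MeOH)
Reagents that add atoms: sulfur trioxide–triethylamine complex, CC[N+](CC)(CC)S(=O)(=O)[O-]
Why: O-sulfation of phenols with an amine–SO3 complex; the 7-hydroxyl and the free ring B hydroxyl should react, whereas the 5-hydroxyl is tied up in the hydrogen bond to the C4 carbonyl and is the least nucleophilic.

Step 11
Reactants: 19 bis(triethylammonium) ketal disulfate
Product: 21 tricetin 7,3'-disulfate (free acid), via triethylammonium disulfate salt 20 (not isolated)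
Conditions: H2 (1 atm), 10% Pd/C, MeOH/THF, 25 °C; filter; Dowex 50WX8 (H+ form), H2O, 0 °C; freeze-dry
Reagents that add atoms: none
Why: Hydrogenolysis of the two benzylic C–O bonds of the diphenylmethylene ketal should free the catechol (diphenylmethane is lost) while aryl sulfate anions are inert to H2 over Pd/C, and cold cation exchange replaces triethylammonium by protons.

**Compound list**

1 | 5-ethynyl-1,2,3-trimethoxybenzene | C#Cc1cc(OC)c(OC)c(OC)c1 | starting material
2 | 3-(3,4,5-trimethoxyphenyl)prop-2-ynal | O=CC#Cc1cc(OC)c(OC)c(OC)c1 | intermediate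
3 | nitromethane | C[N+](=O)[O-] | starting material
4 | 1-nitro-4-(3,4,5-trimethoxyphenyl)but-3-yn-2-ol (racemic) | OC(C[N+](=O)[O-])C#Cc1cc(OC)c(OC)c(OC)c1 | intermediate
5 | 1-nitro-4-(3,4,5-trimethoxyphenyl)but-3-yn-2-one | O=C(C[N+](=O)[O-])C#Cc1cc(OC)c(OC)c(OC)c1 | intermediate
6 | 1-ethoxy-2-nitro-5-(3,4,5-trimethoxyphenyl)pent-1-en-4-yn-3-one (E/Z mixture) | CCOC=C([N+](=O)[O-])C(=O)C#Cc1cc(OC)c(OC)c(OC)c1 | intermediate
7 | 1-hydroxy-2-nitro-5-(3,4,5-trimethoxyphenyl)pent-1-en-4-yn-3-one (enol of the formyl nitro ketone) | OC=C([N+](=O)[O-])C(=O)C#Cc1cc(OC)c(OC)c(OC)c1 | intermediate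
8 | 5-nitro-2-(3,4,5-trimethoxyphenyl)-4H-pyran-4-one | COc1cc(-c2cc(=O)c([N+](=O)[O-])co2)cc(OC)c1OC | intermediate
9 | 1,1-dimethoxyethene | C=C(OC)OC | starting material
10 | acetyl chloride | CC(=O)Cl | starting material
11 | 4,4-dimethoxybut-3-en-2-one | CC(=O)C=C(OC)OC | intermediate
12 | 1,1-dimethoxy-3-(trimethylsilyloxy)buta-1,3-diene | COC(OC)=CC(=C)O[Si](C)(C)C | intermediate
13 | cis-fused 5,5-dimethoxy-4a-nitro-7-(trimethylsilyloxy)-2-(3,4,5-trimethoxyphenyl)-4a,5,8,8a-tetrahydro-4H-chromen-4-one (NO2 at C4a and H at C8a on the same face; racemic, one enantiomer drawn) | COc1cc(cc(OC)c1OC)C1=CC(=O)[C@]2([N+](=O)[O-])[C@H](O1)CC(O[Si](C)(C)C)=CC2(OC)OC | intermediate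
14 | 5,5-dimethoxy-7-(trimethylsilyloxy)-2-(3,4,5-trimethoxyphenyl)-5,8-dihydro-4H-chromen-4-one | COc1cc(cc(OC)c1OC)C1=CC(=O)C2=C(O1)CC(O[Si](C)(C)C)=CC2(OC)OC | intermediate
15 | 5-methoxy-7-(trimethylsilyloxy)-2-(3,4,5-trimethoxyphenyl)-4H-chromen-4-one | COc1cc(-c2cc(=O)c3c(OC)cc(O[Si](C)(C)C)cc3o2)cc(OC)c1OC | intermediate
16 | 7-hydroxy-5-methoxy-2-(3,4,5-trimethoxyphenyl)-4H-chromen-4-one | COc1cc(-c2cc(=O)c3c(OC)cc(O)cc3o2)cc(OC)c1OC | intermediate
17 | tricetin, 5,7-dihydroxy-2-(3,4,5-trihydroxyphenyl)-4H-chromen-4-one | O=c1cc(-c2cc(O)c(O)c(O)c2)oc2cc(O)cc(O)c12 | intermediate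
18 | 5,7-dihydroxy-2-(7-hydroxy-2,2-diphenyl-1,3-benzodioxol-5-yl)-4H-chromen-4-one | O=c1cc(-c2cc(O)c3OC(c4ccccc4)(c4ccccc4)Oc3c2)oc2cc(O)cc(O)c12 | intermediate
19 | bis(triethylammonium) 5-hydroxy-4-oxo-2-(2,2-diphenyl-7-sulfonatooxy-1,3-benzodioxol-5-yl)-4H-chromen-7-yl sulfate | O=c1cc(-c2cc(OS(=O)(=O)[O-])c3OC(c4ccccc4)(c4ccccc4)Oc3c2)oc2cc(OS(=O)(=O)[O-])cc(O)c12.CC[NH+](CC)CC.CC[NH+](CC)CC | intermediate
20 | bis(triethylammonium) salt of tricetin 7,3'-disulfate | O=c1cc(-c2cc(O)c(O)c(OS(=O)(=O)[O-])c2)oc2cc(OS(=O)(=O)[O-])cc(O)c12.CC[NH+](CC)CC.CC[NH+](CC)CC | intermediate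
21 | tricetin 7,3'-disulfate | O=c1cc(-c2cc(O)c(O)c(OS(=O)(=O)O)c2)oc2cc(OS(=O)(=O)O)cc(O)c12 | target

Total step count: 11. Longest linear sequence: 9 steps (steps 1, 2, 3, 4, 7, 8, 9, 10, 11).

**Steps most likely to fail**

Step 7 (the new method).
- Risk: the diene may add only once, as a Mukaiyama–Michael addition at C6 without ring closure. The pyranone ring may open by retro-oxa-Michael reaction. The diene may be consumed by the acid set free before it cycloadds.
- Fallback (known flavone synthesis from an o-hydroxyaryl ynone): it sets out from alkyne 1. Lithiation (n-BuLi, THF, −78 °C) and addition to 2,4,6-trimethoxybenzaldehyde would give racemic 1-(2,4,6-trimethoxyphenyl)-3-(3,4,5-trimethoxyphenyl)prop-2-yn-1-ol F1. MnO2 in CH2Cl2 would oxidise it to 1-(2,4,6-trimethoxyphenyl)-3-(3,4,5-trimethoxyphenyl)prop-2-yn-1-one F2. BCl3 (CH2Cl2, −78 → 0 °C) would remove, through chelation, only one methyl ortho to the carbonyl and give 1-(2-hydroxy-4,6-dimethoxyphenyl)-3-(3,4,5-trimethoxyphenyl)prop-2-yn-1-one F3. TfOH- or DMAP-catalysed 6-endo-dig oxa-Michael closure would give 5,7-dimethoxy-2-(3,4,5-trimethoxyphenyl)-4H-chromen-4-one F4. BBr3 as in step 8 would cleave all five ethers, and the fallback comes back to the route at tricetin 17.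

Step 4.
- Risk: retro-Claisen loss of the formyl group from 7 in the aqueous acid, or slow ring closure because the enol oxygen is deactivated by the nitro group.
- Fallback (ring closure by condensation in place of addition to the alkyne): it sets out from nitro ynone 5. Acid-catalysed hydration of the ynone (aq H2SO4, AcOH), with water adding at the aryl-bearing carbon, would give 1-nitro-4-(3,4,5-trimethoxyphenyl)butane-2,4-dione F5. C-formylation of its nitromethylene and cyclodehydration with acetic formic anhydride and HCO2Na, the way 3-nitrochromones are made from 2-hydroxy-ω-nitroacetophenones, comes back to the route at nitropyranone 8.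

Step 10.
- Risk: over-sulfation at the chelated 5-hydroxyl, incomplete sulfation at the ring B hydroxyl flanked by the ketal oxygen, and hydrolytic loss of sulfate during purification of the salts.
- Fallback (masked, neutral sulfate diesters in place of direct sulfation): it sets out from ketal 18. 2,2,2-Trichloroethyl chlorosulfate (ClS(=O)(=O)OCC(Cl)(Cl)Cl), Et3N and DMAP in THF at 0 °C would give 5-hydroxy-4-oxo-2-[2,2-diphenyl-7-(2,2,2-trichloroethoxysulfonyloxy)-1,3-benzodioxol-5-yl]-4H-chromen-7-yl 2,2,2-trichloroethyl sulfate F6, which can be chromatographed on silica. Zn and HCO2NH4 in MeOH would unmask both sulfates by reductive elimination and give the diammonium salt of the ketal disulfate F7. Hydrogenolysis under the conditions of step 11 would give the diammonium salt of tricetin 7,3'-disulfate F8, and the cold H+ resin of step 11 comes back to the route at target 21.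

**Further compounds**

F1 | step 7 | 1-(2,4,6-trimethoxyphenyl)-3-(3,4,5-trimethoxyphenyl)prop-2-yn-1-ol (racemic) | COc1cc(OC)c(C(O)C#Cc2cc(OC)c(OC)c(OC)c2)c(OC)c1
F2 | step 7 | 1-(2,4,6-trimethoxyphenyl)-3-(3,4,5-trimethoxyphenyl)prop-2-yn-1-one | COc1cc(OC)c(C(=O)C#Cc2cc(OC)c(OC)c(OC)c2)c(OC)c1
F3 | step 7 | 1-(2-hydroxy-4,6-dimethoxyphenyl)-3-(3,4,5-trimethoxyphenyl)prop-2-yn-1-one | COc1cc(O)c(C(=O)C#Cc2cc(OC)c(OC)c(OC)c2)c(OC)c1
F4 | step 7 | 5,7-dimethoxy-2-(3,4,5-trimethoxyphenyl)-4H-chromen-4-one | COc1cc(OC)c2c(c1)oc(-c1cc(OC)c(OC)c(OC)c1)cc2=O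
F5 | step 4 | 1-nitro-4-(3,4,5-trimethoxyphenyl)butane-2,4-dione | O=C(C[N+](=O)[O-])CC(=O)c1cc(OC)c(OC)c(OC)c1
F6 | step 10 | 5-hydroxy-4-oxo-2-[2,2-diphenyl-7-(2,2,2-trichloroethoxysulfonyloxy)-1,3-benzodioxol-5-yl]-4H-chromen-7-yl 2,2,2-trichloroethyl sulfate | O=c1cc(-c2cc(OS(=O)(=O)OCC(Cl)(Cl)Cl)c3OC(c4ccccc4)(c4ccccc4)Oc3c2)oc2cc(OS(=O)(=O)OCC(Cl)(Cl)Cl)cc(O)c12
F7 | step 10 | diammonium 5-hydroxy-4-oxo-2-(2,2-diphenyl-7-sulfonatooxy-1,3-benzodioxol-5-yl)-4H-chromen-7-yl sulfate | O=c1cc(-c2cc(OS(=O)(=O)[O-])c3OC(c4ccccc4)(c4ccccc4)Oc3c2)oc2cc(OS(=O)(=O)[O-])cc(O)c12.[NH4+].[NH4+]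
F8 | step 10 | diammonium salt of tricetin 7,3'-disulfate | O=c1cc(-c2cc(O)c(O)c(OS(=O)(=O)[O-])c2)oc2cc(OS(=O)(=O)[O-])cc(O)c12.[NH4+].[NH4+]
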